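## The problem

The target is a flavonol, a 2-aryl-3-hydroxychromen-4-one in which benzo ring A is fused to pyranone ring C across C4a–C8a and ring B, a 4-hydroxyphenyl group, sits on C2. It has no stereocentre, so the difficulty is one of position only. Ring A is pentasubstituted, with oxygen on C5 and C7, the ring oxygen on C8a, the C4 acyl carbon on C4a and a 4-hydroxybenzyl group on C8, which leaves C6 as the only CH. C6 and C8 of a 5,7-dioxygenated flavonoid are electronically almost alike, so benzylation of a preformed phloroglucinol ring, or closure of ring C onto a ring with two free ortho oxygens, cannot be relied on to place the benzyl group at C8 alone, and hot strong acid can exchange the two positions by opening and reclosing ring C (Wessely–Moser rearrangement). The four phenols and the C3 enol make the free compound sensitive to air in base, so they must stay masked to the end, and the masks must then come off without loss or shift of the electron-rich benzyl group at the doubly benzylic CH2. The enabling feature is ring A itself: C5–C6–C7–C8 carries O, H, O and C-benzyl, which is the chain of a γ-benzylated acetoacetate in its dienol form, and C8a–C4a carries a heteroatom site beside an ester-level carbon, which is a 3-halopropiolate. Joining the two by cycloaddition fixes every ring A substituent by connectivity and leaves C8a as the only atom from which ring C can close.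

## Retrosynthesis

Flavonoid numbering is used for ring positions; locants inside compound names are systematic.

**16 from 15.** The five O–CH3 bonds of the pentamethyl ether 15 are cut last. Methyl ethers are the only masks compatible with the ketene acetal chemistry used earlier, and one reagent removes all of them. The forward step must cleave two chelated and three anisole-type ethers without acid-induced movement of the C8 benzyl group.

**15 from 14.** The O1–C8a bond is cut, giving the 1-(2-bromoaryl)-2-methoxy-1,3-diketone 14. Closing ring C by C–O coupling at a halogen is preferred to cyclodehydration of a phenol because ring A then carries a single site able to close, so a 6-benzyl isomer cannot form. The forward reaction is an intramolecular enolate O-arylation at a hindered, electron-rich aryl bromide.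

**14 from 11 (through 13) and 12.** The C3–C4 bond is cut, giving the ring A acid 11 and the ring B ketone 12, which brings C2, C3, the C3 oxygen and ring B in one piece. A direct Claisen condensation on the methyl ester 10 is rejected because its carbonyl is flanked by bromine and methoxy; the acid chloride 13 is reactive enough to be C-acylated by the lithium enolate of 12.

**11 from 10 from 9.** These are functional-group changes: O-methylation of the C5 phenol and cleavage of the hindered methyl ester at its O–CH3 bond. Attack at the methyl carbon bypasses the shielded carbonyl.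

**9 from 5 and 7 (through 8).** The C8–C8a and C4a–C5 bonds are cut by a retro-Diels–Alder transform. This takes the fully substituted arene 9 back to diene 5, which carries C5 to C8 with both oxygens and the benzyl group, and bromoalkyne 7, which carries C8a with bromine and C4a with the ester. Against building ring A by substitution of an arene, this cut fixes the benzyl group between the C7 oxygen and the future ring oxygen by construction. The forward reaction needs correct end-to-end matching of the two polarised partners and retention of bromine during aromatisation.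

**5 from 4 from 3 from 1 and 2; 7 from 6.** Diene 5 is the silyl dienolate of enol ether 4, which comes from β-keto ester 3, itself the γ-benzylation product of methyl acetoacetate 1 with 4-methoxybenzyl chloride 2. Alkyne 7 is made by brominating methyl propiolate 6. All five carbons of the diene chain and the benzyl group come from two bulk chemicals.

## Roads not taken

Alternative 1: Ring A is cut at C4a–C8a of a chalcone. Forward, Mg(OMe)2 in methanol opens the pyranone A1, 4-hydroxy-3-(4-methoxybenzyl)-6-[(E)-4-(4-methoxyphenyl)-2-oxobut-3-enyl]pyran-2-one, to the triketo ester A2, methyl (E)-2-(4-methoxybenzyl)-9-(4-methoxyphenyl)-3,5,7-trioxonon-8-enoate. The C6 methylene of A2 then attacks the ester in a Claisen cyclisation to give the chalcone A3, (E)-1-[2,4,6-trihydroxy-3-(4-methoxybenzyl)phenyl]-3-(4-methoxyphenyl)prop-2-en-1-one.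
- Merits: the route is biomimetic and delivers ring A with all three oxygens at the right level, with no halogen handle, no CuI-catalysed step and no ester adjustment. In that respect it is more economical than the chosen plan.
- Weak points: the Claisen mode must beat aldol cyclisation of the same chain, and the enone of A2 is exposed to methoxide. More seriously, A3 has two free hydroxyls ortho to the carbonyl, so ring C can close onto either, and the one next to the benzyl group is the more hindered. Oxidative closure of chalcones bearing a 6'-hydroxyl also tends towards five-membered rings. A1 itself must first be assembled from a benzylated pyranone and a cinnamoyl unit.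
- Comparison: the positional problem returns after the key step. The chosen plan pays with three adjustment steps but leaves only one oxygen site for ring closure.

Alternative 2: Ring A is cut at C8–C8a, C7–C8, C5–C6 and C4a–C5, on a preformed pyranone. Forward, irradiation of the diazo ketone A4, 6-[2-diazo-3-(4-methoxyphenyl)propanoyl]-3-methoxy-2-(4-methoxyphenyl)pyran-4-one, triggers a Wolff shift. The resulting vinylketene is captured by ethoxyacetylene A5 in a [2+2] addition, and four-electron opening and six-electron closure give the chromone A6, 7-ethoxy-5-hydroxy-3-methoxy-8-(4-methoxybenzyl)-2-(4-methoxyphenyl)chromen-4-one.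
- Merits: it is more convergent than the chosen plan. Rings B and C arrive intact, the benzyl position is fixed because the benzyl group already sits on the diazo carbon that becomes C8, and the C5 hydroxyl of A6 is formed free.
- Weak points: A4 is an α-alkyl diazo ketone with benzylic β-hydrogens, so 1,2-hydride shift of the carbene competes with the Wolff shift. The pyranone is itself photoactive, and making the acylpyranone A4 is a multistep task placed before the risky step. The C7 oxygen of A6 arrives as an ethyl ether from A5, which must be cleaved with the methyl ethers at the end.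
- Comparison: positional control is equal. The chosen plan sets against the higher convergence the fact that its uncertain step is run early, on material three steps from bulk chemicals.

Alternative 3: Ring C is cut at C3–C4. Forward, SmI2 reduces the aromatic aldehyde of the dialdehyde A7, 4,6-dimethoxy-3-(4-methoxybenzyl)-2-[1-(4-methoxyphenyl)-2-oxoethoxy]benzaldehyde, to a ketyl that adds to the aliphatic aldehyde. This gives the diol A8, 5,7-dimethoxy-8-(4-methoxybenzyl)-2-(4-methoxyphenyl)chromane-3,4-diol.
- Merits: the ring closure is mild and neutral, and probably more dependable than a CuI-catalysed coupling at a hindered bromide.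
- Weak points: it does not address ring A, so the pentasubstituted aldehyde must still be made by some regiocontrolled route. A7 is an enolisable α-aryloxy aldehyde of limited stability. A8 carries three stereocentres that are set only to be erased by two oxidations on the way to the flavonol.
- Comparison: the ring C step is better than step 9 of the chosen plan. Against that, the chosen plan solves the ring A problem, which this route leaves open, and reaches the flavonol oxidation level without redox detours.

Key step: step 5

Assumption: ketone 12 is taken as purchasable, and diene 5 is used as the crude isomer mixture in which the drawn 1Z,3Z isomer is expected to predominate (the C1 geometry has no consequence because C1 becomes aromatic).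

## Route

Step 1
Reactants: 1 methyl acetoacetate; 2 4-methoxybenzyl chloride
Product: 3 methyl 5-(4-methoxyphenyl)-3-oxopentanoate
Conditions: NaH, THF, 0 °C; n-BuLi, 0 °C; 2, 0 °C to rt; aq. HCl
Reagents that add atoms: none
Why: γ-Alkylation of a β-keto ester dianion: the second deprotonation creates the more basic terminal carbanion, which alone is alkylated by the reactive benzylic chloride.

Step 2
Reactants: 3 methyl 5-(4-methoxyphenyl)-3-oxopentanoate
Product: 4 methyl (E)-3-methoxy-5-(4-methoxyphenyl)pent-2-enoate
Conditions: HC(OMe)3, H2SO4 (cat.), MeOH, rt to 60 °C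
Reagents that add atoms: trimethyl orthoformate, COC(OC)OC
Why: Acid-catalysed ketalisation and loss of methanol should give the conjugated β-methoxy enoate as the more stable E isomer (the standard preparation of 3-alkoxy-2-enoates); any deconjugated isomer gives the same dienolate in step 3.

Step 3
Reactants: 4 methyl (E)-3-methoxy-5-(4-methoxyphenyl)pent-2-enoate
Product: 5 (1Z,3Z)-1,3-dimethoxy-5-(4-methoxyphenyl)-1-(trimethylsilyloxy)penta-1,3-diene
Conditions: LiN(i-Pr)2, THF, −78 °C; Me3SiCl, −78 °C to rt; used crude
Reagents that add atoms: chlorotrimethylsilane, C[Si](C)(C)Cl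
Why: Kinetic γ-deprotonation of the β-alkoxy enoate gives the extended dienolate, which is silylated on oxygen (standard preparation of vinylketene silyl acetals); the benzyl group should prefer the outward position on C4, the geometry needed for cycloaddition.

Step 4
Reactants: 6 methyl propiolate
Product: 7 methyl 3-bromopropiolate
Conditions: NBS, AgNO3 (cat.), acetone, rt; handled as a solution
Reagents that add atoms: N-bromosuccinimide, O=C1CCC(=O)N1Br
Why: AgNO3-catalysed electrophilic bromination of a terminal alkyne through its silver acetylide, the usual route to 3-halopropiolates.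

Step 5
Reactants: 5 (1Z,3Z)-1,3-dimethoxy-5-(4-methoxyphenyl)-1-(trimethylsilyloxy)penta-1,3-diene; 7 methyl 3-bromopropiolate
Product: 9 methyl 2-bromo-6-hydroxy-4-methoxy-3-(4-methoxybenzyl)benzoate, via cyclohexadiene cycloadduct 8 (not isolated)
Conditions: 7 (1.5 equiv), PhMe, 0 °C to 60 °C; then 1 M HCl, THF, rt
Reagents that add atoms: none
Why: The electron-rich diene 5 (largest HOMO coefficient at the benzyl-bearing terminus) and the electron-poor alkyne 7 (largest LUMO coefficient at the bromine-bearing β-carbon) should combine in a normal-demand, concerted but asynchronous [4+2] cycloaddition in which the C8–C8a bond runs ahead of the C4a–C5 bond between the ketene acetal carbon and the ester-bearing carbon. The closest known reaction type is the cycloaddition and aromatisation of 1-alkoxy-1-silyloxy-3-alkoxybutadienes with acetylenic esters to give salicylates, together with the established use of 3-halopropiolates as dienophiles. Ring A is closed by the intermolecular cycloaddition itself, both bonds forming suprafacially on each partner to give the 1,4-cyclohexadiene 8. Aromatisation follows because ring carbon 6 of 8 is a mixed ketal: ionisation of methoxide assisted by the silyloxy oxygen and loss of the proton on ring carbon 3 (a net 1,4-elimination of methanol), then hydrolysis of the aryl silyl ether on acidic work-up, should give phenol 9; if silanol leaves instead of methanol the product is 10, and the material converges in step 6. The two sp3 centres of 8 (ring carbons 3 and 6, cis-related through the diene geometry) are both erased, so no stereocontrol is needed and 9 is achiral. Two selectivities are required: the regiochemistry that puts benzyl next to bromine, secured by the push–pull polarisation of both partners, and cycloaddition in preference to conjugate addition–elimination or halophilic attack at the C–Br bond, favoured by a non-polar solvent, the absence of Lewis acid or fluoride, and the outward benzyl group of the 3Z diene. Bromine is retained because it sits on an sp2 carbon of 8 and cannot serve as the leaving group of the aromatising elimination, whereas the ketal methoxy group can.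

Step 6
Reactants: 9 methyl 2-bromo-6-hydroxy-4-methoxy-3-(4-methoxybenzyl)benzoate
Product: 10 methyl 2-bromo-4,6-dimethoxy-3-(4-methoxybenzyl)benzoate
Conditions: MeI, K2CO3, DMF, 50 °C
Reagents that add atoms: iodomethane, CI
Why: Williamson O-methylation of the hydrogen-bonded salicylate phenol; the polar solvent and gentle heating overcome the hydrogen bond, and the ester and aryl bromide are inert.

Step 7
Reactants: 10 methyl 2-bromo-4,6-dimethoxy-3-(4-methoxybenzyl)benzoate
Product: 11 2-bromo-4,6-dimethoxy-3-(4-methoxybenzyl)benzoic acid
Conditions: LiI, pyridine, reflux; then cold aq. HCl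
Reagents that add atoms: none
Why: The ester carbonyl is shielded by ortho bromine and ortho methoxy, so the ester is cleaved by SN2 attack of iodide on the ester methyl (alkyl–oxygen cleavage), the standard remedy for hindered methyl esters; aryl methyl ethers react far more slowly because phenoxide is the poorer leaving group, and cold acidification guards against protodecarboxylation.

Step 8
Reactants: 11 2-bromo-4,6-dimethoxy-3-(4-methoxybenzyl)benzoic acid; 12 2-methoxy-1-(4-methoxyphenyl)ethanone
Product: 14 1-[2-bromo-4,6-dimethoxy-3-(4-methoxybenzyl)phenyl]-2-methoxy-3-(4-methoxyphenyl)propane-1,3-dione, via aroyl chloride 13 (not isolated)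
Conditions: (COCl)2, DMF (cat.), CH2Cl2, 0 °C to rt, evaporate; 12 (2.2 equiv), LiN(SiMe3)2 (2.2 equiv), THF, −78 °C, then 13, −78 to 0 °C; aq. HCl
Reagents that add atoms: none
Why: The acid chloride is reactive enough to offset the two ortho substituents, and C-acylation of a ketone lithium enolate by an aroyl chloride is the standard entry to flavonoid 1,3-diketones; the second equivalent of enolate deprotonates the more acidic product and holds it as its chelated enolate.

Step 9
Reactants: 14 1-[2-bromo-4,6-dimethoxy-3-(4-methoxybenzyl)phenyl]-2-methoxy-3-(4-methoxyphenyl)propane-1,3-dione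
Product: 15 3,5,7-trimethoxy-8-(4-methoxybenzyl)-2-(4-methoxyphenyl)-4H-chromen-4-one
Conditions: CuI (10 mol %), 1,10-phenanthroline (20 mol %), K2CO3, dry DMF, 110 °C
Reagents that add atoms: none
Why: Intramolecular Ullmann-type C–O coupling: the diketone enolate binds monovalent copper, the C–Br bond ortho to the carbonyl is activated, and the enolate oxygen on the ring B side closes the six-membered ring C, as known for 1-(2-bromoaryl)-1,3-diketones giving flavones; C-arylation would require a four-membered ring and is excluded.

Step 10
Reactants: 15 3,5,7-trimethoxy-8-(4-methoxybenzyl)-2-(4-methoxyphenyl)-4H-chromen-4-one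
Product: 16 8-C-p-hydroxybenzylkaempferol, 3,5,7-trihydroxy-8-(4-hydroxybenzyl)-2-(4-hydroxyphenyl)-4H-chromen-4-one
Conditions: BBr3 (12 equiv), CH2Cl2, −78 °C to rt; then MeOH–H2O, 0 °C
Reagents that add atoms: none
Why: Lewis-acid ether cleavage: boron binds each ether oxygen and bromide attacks the methyl group, the standard global demethylation of polymethoxyflavones; the C3 and C5 ethers are chelation-assisted, the three anisole-type ethers follow at room temperature, and a cold quench limits exposure of the benzyl group to hot acid.

## Compound list

1 | methyl acetoacetate | CC(=O)CC(=O)OC | starting material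
2 | 4-methoxybenzyl chloride | COc1ccc(CCl)cc1 | starting material
3 | methyl 5-(4-methoxyphenyl)-3-oxopentanoate | COC(=O)CC(=O)CCc1ccc(OC)cc1 | intermediate
4 | methyl (E)-3-methoxy-5-(4-methoxyphenyl)pent-2-enoate | COC(=O)/C=C(/OC)CCc1ccc(OC)cc1 | intermediate
5 | (1Z,3Z)-1,3-dimethoxy-5-(4-methoxyphenyl)-1-(trimethylsilyloxy)penta-1,3-diene | CO/C(O[Si](C)(C)C)=C/C(OC)=C/Cc1ccc(OC)cc1 | intermediate
6 | methyl propiolate | C#CC(=O)OC | starting material
7 | methyl 3-bromopropiolate | COC(=O)C#CBr | intermediate
8 | methyl 2-bromo-4,6-dimethoxy-3-(4-methoxybenzyl)-6-(trimethylsilyloxy)cyclohexa-1,4-diene-1-carboxylate (racemic, 3-benzyl cis to 6-methoxy) | COC(=O)C1=C(Br)[C@H](Cc2ccc(OC)cc2)C(OC)=C[C@@]1(OC)O[Si](C)(C)C | intermediate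
9 | methyl 2-bromo-6-hydroxy-4-methoxy-3-(4-methoxybenzyl)benzoate | COC(=O)c1c(O)cc(OC)c(Cc2ccc(OC)cc2)c1Br | intermediate
10 | methyl 2-bromo-4,6-dimethoxy-3-(4-methoxybenzyl)benzoate | COC(=O)c1c(OC)cc(OC)c(Cc2ccc(OC)cc2)c1Br | intermediate
11 | 2-bromo-4,6-dimethoxy-3-(4-methoxybenzyl)benzoic acid | OC(=O)c1c(OC)cc(OC)c(Cc2ccc(OC)cc2)c1Br | intermediate
12 | 2-methoxy-1-(4-methoxyphenyl)ethanone | COCC(=O)c1ccc(OC)cc1 | starting material
13 | 2-bromo-4,6-dimethoxy-3-(4-methoxybenzyl)benzoyl chloride | ClC(=O)c1c(OC)cc(OC)c(Cc2ccc(OC)cc2)c1Br | intermediate
14 | 1-[2-bromo-4,6-dimethoxy-3-(4-methoxybenzyl)phenyl]-2-methoxy-3-(4-methoxyphenyl)propane-1,3-dione (racemic, enolisable at C2) | COC(C(=O)c1ccc(OC)cc1)C(=O)c1c(OC)cc(OC)c(Cc2ccc(OC)cc2)c1Br | intermediate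
15 | 3,5,7-trimethoxy-8-(4-methoxybenzyl)-2-(4-methoxyphenyl)-4H-chromen-4-one | COc1ccc(Cc2c(OC)cc(OC)c3c(=O)c(OC)c(-c4ccc(OC)cc4)oc23)cc1 | intermediate
16 | 8-C-p-hydroxybenzylkaempferol | O=c1c(O)c(-c2ccc(O)cc2)oc2c(Cc3ccc(O)cc3)c(O)cc(O)c12 | target

## Step count and least certain steps

Total: 10 steps. Longest linear sequence: 9 steps (1, 2, 3, 5, 6, 7, 8, 9, 10); step 4 is a one-step branch.

**Step 5 (key step).** The polar reactivity of the silyl ketene acetal may overtake the cycloaddition. Conjugate addition to the bromoalkyne followed by loss of bromide, or halophilic attack on bromine, would consume both partners, and the bond between the benzyl-bearing diene terminus and the bromine-bearing carbon is sterically slow. The fallback gives up the cycloaddition and builds the same ring from an arene; it sets out from 2 and returns at 11. Commercial 1-bromo-3,5-dimethoxybenzene is iodinated (N-iodosuccinimide, MeCN) para to a methoxy group to give 1-bromo-2-iodo-3,5-dimethoxybenzene F1. In parallel, 2 is converted with Zn dust and LiCl in THF into (4-methoxybenzyl)zinc chloride F2. Negishi coupling of the two at the carbon–iodine bond (Pd(PPh3)4, zerovalent palladium) should give 1-bromo-3,5-dimethoxy-2-(4-methoxybenzyl)benzene F3. Vilsmeier–Haack formylation (POCl3, DMF), directed para to methoxy and ortho to bromine, should then give 2-bromo-4,6-dimethoxy-3-(4-methoxybenzyl)benzaldehyde F4, and Pinnick oxidation (NaClO2, NaH2PO4, 2-methyl-2-butene) leads to 11. This route relies twice on para-directed electrophilic substitution instead of on connectivity.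

**Step 8.** O-acylation of the enolate, or sluggish attack at the doubly ortho-substituted acyl carbon, may lower the share of C-acylation. The fallback reverses the polarity of the diketone synthesis; it sets out from 11 (through its chloride 13) and returns at 14. Chloride 13 and excess CH2N2 give 1-[2-bromo-4,6-dimethoxy-3-(4-methoxybenzyl)phenyl]-2-diazoethanone F5. Rh2(OAc)4-catalysed O–H insertion into methanol then gives 1-[2-bromo-4,6-dimethoxy-3-(4-methoxybenzyl)phenyl]-2-methoxyethanone F6, whose lithium enolate (LiN(SiMe3)2) is acylated by the unhindered 4-methoxybenzoyl chloride to give 14.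

**Step 9.** Oxidative activation of the bromide, which is flanked by the benzyl group on an electron-rich ring, may be slow. Protodebromination or base-induced retro-Claisen cleavage of the diketone could then compete. The fallback installs the oxygen before the acylation and closes ring C by dehydration; it sets out from 11 and returns at 15. Carboxylate-assisted Ullmann hydroxylation (Cu2O cat., aq. KOH, 100 °C) gives 2-hydroxy-4,6-dimethoxy-3-(4-methoxybenzyl)benzoic acid F7. Acetone, trifluoroacetic anhydride and trifluoroacetic acid convert it into 5,7-dimethoxy-8-(4-methoxybenzyl)-2,2-dimethyl-4H-1,3-benzodioxin-4-one F8. The lithium enolate of 12 opens this acetonide with loss of acetone to give 1-[2-hydroxy-4,6-dimethoxy-3-(4-methoxybenzyl)phenyl]-2-methoxy-3-(4-methoxyphenyl)propane-1,3-dione F9, and cyclodehydration (H2SO4 cat., AcOH) gives 15. Only one phenolic oxygen is present, so the benzyl position stays fixed.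

**Step 3.** Formation of the wrong C3=C4 geometry (benzyl inward), partial C-silylation, or hydrolysis during isolation would leave a diene that does not cycloadd. The fallback changes the diene class; it sets out from 3 and returns at 10. Keto ester 3 is silylated (Me3SiCl, Et3N) to methyl 5-(4-methoxyphenyl)-3-(trimethylsilyloxy)pent-2-enoate F10. LiN(i-Pr)2 and Me3SiCl then give 1-methoxy-5-(4-methoxyphenyl)-1,3-bis(trimethylsilyloxy)penta-1,3-diene F11. Cycloaddition of this bis-silyl diene with 7 and acidic work-up should give methyl 2-bromo-4,6-dihydroxy-3-(4-methoxybenzyl)benzoate F12, and double O-methylation (MeI, K2CO3) gives 10.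

**Step 10.** Incomplete cleavage of the anisole-type ethers, or acid-promoted loss or migration of the benzyl group during a warm quench, may occur. The fallback replaces electrophilic cleavage by a chelation-controlled stage followed by a nucleophilic one; it sets out from 15 and returns at 16. BCl3 (CH2Cl2, −78 to 0 °C) removes the C5 methyl group to give 5-hydroxy-3,7-dimethoxy-8-(4-methoxybenzyl)-2-(4-methoxyphenyl)-4H-chromen-4-one F13. Excess NaSEt in DMF at 140 °C under argon then cleaves the remaining four methyl ethers by SN2 attack on methyl, without protic acid, to give 16.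

## Further compounds

F1 | step 5 | 1-bromo-2-iodo-3,5-dimethoxybenzene | COc1cc(Br)c(I)c(OC)c1
F2 | step 5 | (4-methoxybenzyl)zinc chloride | COc1ccc(C[Zn]Cl)cc1
F3 | step 5 | 1-bromo-3,5-dimethoxy-2-(4-methoxybenzyl)benzene | COc1ccc(Cc2c(Br)cc(OC)cc2OC)cc1
F4 | step 5 | 2-bromo-4,6-dimethoxy-3-(4-methoxybenzyl)benzaldehyde | COc1ccc(Cc2c(OC)cc(OC)c(C=O)c2Br)cc1
F5 | step 8 | 1-[2-bromo-4,6-dimethoxy-3-(4-methoxybenzyl)phenyl]-2-diazoethanone | COc1ccc(Cc2c(OC)cc(OC)c(C(=O)C=[N+]=[N-])c2Br)cc1
F6 | step 8 | 1-[2-bromo-4,6-dimethoxy-3-(4-methoxybenzyl)phenyl]-2-methoxyethanone | COCC(=O)c1c(OC)cc(OC)c(Cc2ccc(OC)cc2)c1Br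
F7 | step 9 | 2-hydroxy-4,6-dimethoxy-3-(4-methoxybenzyl)benzoic acid | OC(=O)c1c(OC)cc(OC)c(Cc2ccc(OC)cc2)c1O
F8 | step 9 | 5,7-dimethoxy-8-(4-methoxybenzyl)-2,2-dimethyl-4H-1,3-benzodioxin-4-one | COc1ccc(Cc2c(OC)cc(OC)c3c2OC(C)(C)OC3=O)cc1
F9 | step 9 | 1-[2-hydroxy-4,6-dimethoxy-3-(4-methoxybenzyl)phenyl]-2-methoxy-3-(4-methoxyphenyl)propane-1,3-dione (racemic, enolisable) | COC(C(=O)c1ccc(OC)cc1)C(=O)c1c(OC)cc(OC)c(Cc2ccc(OC)cc2)c1O
F10 | step 3 | methyl 5-(4-methoxyphenyl)-3-(trimethylsilyloxy)pent-2-enoate (E/Z mixture) | COC(=O)C=C(CCc1ccc(OC)cc1)O[Si](C)(C)C
F11 | step 3 | (1Z,3Z)-1-methoxy-5-(4-methoxyphenyl)-1,3-bis(trimethylsilyloxy)penta-1,3-diene | CO/C(O[Si](C)(C)C)=C/C(O[Si](C)(C)C)=C/Cc1ccc(OC)cc1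
F12 | step 3 | methyl 2-bromo-4,6-dihydroxy-3-(4-methoxybenzyl)benzoate | COC(=O)c1c(O)cc(O)c(Cc2ccc(OC)cc2)c1Br
F13 | step 10 | 5-hydroxy-3,7-dimethoxy-8-(4-methoxybenzyl)-2-(4-methoxyphenyl)-4H-chromen-4-one | COc1ccc(Cc2c(OC)cc(O)c3c(=O)c(OC)c(-c4ccc(OC)cc4)oc23)cc1
A1 | alternative 1 | 4-hydroxy-3-(4-methoxybenzyl)-6-[(E)-4-(4-methoxyphenyl)-2-oxobut-3-enyl]pyran-2-one | COc1ccc(/C=C/C(=O)Cc2cc(O)c(Cc3ccc(OC)cc3)c(=O)o2)cc1
A2 | alternative 1 | methyl (E)-2-(4-methoxybenzyl)-9-(4-methoxyphenyl)-3,5,7-trioxonon-8-enoate (racemic, enolisable) | COC(=O)C(Cc1ccc(OC)cc1)C(=O)CC(=O)CC(=O)/C=C/c1ccc(OC)cc1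
A3 | alternative 1 | (E)-1-[2,4,6-trihydroxy-3-(4-methoxybenzyl)phenyl]-3-(4-methoxyphenyl)prop-2-en-1-one | COc1ccc(/C=C/C(=O)c2c(O)cc(O)c(Cc3ccc(OC)cc3)c2O)cc1
A4 | alternative 2 | 6-[2-diazo-3-(4-methoxyphenyl)propanoyl]-3-methoxy-2-(4-methoxyphenyl)pyran-4-one | COc1ccc(CC(=[N+]=[N-])C(=O)c2cc(=O)c(OC)c(-c3ccc(OC)cc3)o2)cc1
A5 | alternative 2 | ethoxyacetylene | CCOC#C
A6 | alternative 2 | 7-ethoxy-5-hydroxy-3-methoxy-8-(4-methoxybenzyl)-2-(4-methoxyphenyl)chromen-4-one | CCOc1cc(O)c2c(=O)c(OC)c(-c3ccc(OC)cc3)oc2c1Cc1ccc(OC)cc1
A7 | alternative 3 | 4,6-dimethoxy-3-(4-methoxybenzyl)-2-[1-(4-methoxyphenyl)-2-oxoethoxy]benzaldehyde (racemic) | O=CC(Oc1c(C=O)c(OC)cc(OC)c1Cc1ccc(OC)cc1)c1ccc(OC)cc1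
A8 | alternative 3 | 5,7-dimethoxy-8-(4-methoxybenzyl)-2-(4-methoxyphenyl)chromane-3,4-diol (racemic, 2,3-trans-3,4-cis) | O[C@@H]1[C@H](O)[C@@H](c2ccc(OC)cc2)Oc2c1c(OC)cc(OC)c2Cc1ccc(OC)cc1
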